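The rate constants are those of an exercise; the flask was simulated.

A small charge of D, less than the E beside it, meets that E, and I wanted to know how much of the E ends as Q.

    X ⇌ L (K1 = 0.44, k1 = 0.012 s⁻¹)
    X → Q (k2 = 0.26 s⁻¹)
    E + D → X + G (k3 = 1.3 M⁻¹ s⁻¹)
    L ⇌ J (K4 = 2.6, k4 = 6.8 × 10⁻⁴ s⁻¹)
    X ⇌ Z (K5 = 30, k5 = 1.9 × 10⁻⁴ s⁻¹)

E 22 mM; D 0.500 equiv; time 25 min

- which holds at 25 min: what has brought the reaction to rest, or that it has not come to rest (D has run out first / it is still moving / forward and back rates have come level / all of E has reacted)
- share of the E used up at 25 min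
- Q at 25 min, in percent of the E charged

- the reaction counts as stopped when no species that holds the E changes by six tenths of a point or more over the second half of the time
- run time (flask): 25 min

Each E that reacts takes one D, so D is the limiting reagent and 50.0 % of the E can pass into X. The Q is then that amount less a small correction, and I reckoned the correction. X goes to Q at 0.26 s⁻¹ and to Z at 1.9 × 10⁻⁴ s⁻¹. It also goes to L at 0.012 s⁻¹, but L returns to X at 0.0273 s⁻¹ and passes on to J at 6.8 × 10⁻⁴ s⁻¹, far more slowly. Taking X to L against X to Q, and L to J against L to X, and multiplying the two ratios cancels the rate constant of the step from X to L: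

leak = (1.9 × 10⁻⁴ s⁻¹ + 0.44 × 6.8 × 10⁻⁴ s⁻¹) / 0.26 s⁻¹ = 0.188 %

This leak is my estimate of the share of the X made that turns aside from Q. It gave me:

Q = 50.0 % × (1 − leak) = 49.9 %, with 0.0941 % in Z and J

One number was not enough, for it holds no clock. [E] does not fall below 11.0 mM, so D halves in 48.5 s at the slowest, which leaves room for about 30.9 halvings within 25 min. With that time far shorter than the run, I reckoned that D ends the reaction at 50.0 % conversion. J returns to L at 2.62 × 10⁻⁴ s⁻¹, a half-life of 44.2 min against a run of 25 min, so part of the J may drain back, and I took the leak as an estimate on the high side.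

The forecast read "D has run out first", 50 % and 49.9 %, holding that “X goes overwhelmingly to irreversible Q”.

The flask gave "D has run out first", with 50.0 % converted and Q at 49.9 %. At 25.0 min Z and J together held 0.0753 %, less than the 0.0941 % from the leak, and J had moved from 0.0474 % at 12.5 min to 0.0391 %. For the neighbour flask with 0.200 equiv of D, the leak gives an estimate of 0.0376 % of the E charged turned aside from Q. That flask gave 20.0 % conversion, Q at 20.0 %, and 0.0301 % in Z and J.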